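## Retrosynthetic overview

1. Target 12 ⇐ bis(benzyl ether) 11 by hydrogenolysis; 11 ⇐ α-hydroxy lactone 8 + benzylic chloride 9 by C-benzylation of the enediolate anti to the C4 substituent (sets C3).
2. 8 ⇐ (R)-β-(3,4-dimethoxybenzyl)butyrolactone 6 by enolate hydroxylation.
3. 6 ⇐ bicyclic lactone 5 by hydrogenolysis of the push–pull cyclopropane bond C1–C6, which unmasks the 3,4-dimethoxybenzyl group.
4. 5 ⇐ diazoacetate 4 by catalytic enantioselective intramolecular cyclopropanation, which closes cyclopropane and lactone together and sets the only catalyst-controlled stereocentre; 4 ⇐ alcohol 1 + acid chloride 2.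
5. Ring order: both arenes are bought; the lactone and the cyclopropane form together in step 2; the cyclopropane is opened in step 3; no further ring is made.

Assumption: 1, 2 and 9 are bought as catalogue compounds; the target is read from its SMILES as the (3S,4S) lactone (hydroxyl cis to the dimethoxybenzyl group, the two benzyl groups trans).

## Route

Step 1
Reactants: 1 (E)-3-(3,4-dimethoxyphenyl)prop-2-en-1-ol; 2 glyoxylic acid chloride p-toluenesulfonylhydrazone
Product: 4 (E)-3-(3,4-dimethoxyphenyl)allyl diazoacetate, via tosylhydrazone ester 3 (not isolated)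
Conditions: 2 (1.8 equiv), PhNMe2 (1.8 equiv), CH2Cl2, 0 °C, 30 min; then Et3N (5 equiv), 0 °C to rt
Reagents that add atoms: none
Why: Acylation of the allylic alcohol by the acid chloride gives ester 3, from which Et3N expels p-toluenesulfinate (Bamford–Stevens-type fragmentation, the House/Corey–Myers diazoacetate synthesis); no stereocentre is formed and the E-alkene is not touched.

Step 2
Reactants: 4 (E)-3-(3,4-dimethoxyphenyl)allyl diazoacetate
Product: 5 (1S,5R,6R)-6-(3,4-dimethoxyphenyl)-3-oxabicyclo[3.1.0]hexan-2-one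
Conditions: Rh2(4R-MPPIM)4 (1 mol %; MPPIM = methyl 2-oxo-1-(3-phenylpropanoyl)imidazolidine-4-carboxylate), CH2Cl2, reflux, 4 added by syringe pump over 10 h
Reagents that add atoms: none
Why: Doyle-type enantioselective intramolecular cyclopropanation (carbene transfer from a chiral divalent-rhodium carboxamidate) closes the cyclopropane and the γ-lactone in the same event, transfers the E-geometry stereospecifically (aryl exo, cis ring fusion), and with the 4R ligand set, by the sense of induction I recall for this catalyst family with allylic diazoacetates, places C6 on the face that makes C5 the future C4 of the target.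

Step 3
Reactants: 5 (1S,5R,6R)-6-(3,4-dimethoxyphenyl)-3-oxabicyclo[3.1.0]hexan-2-one
Product: 6 (R)-4-(3,4-dimethoxybenzyl)dihydrofuran-2(3H)-one
Conditions: H2 (1–3 atm), 10% Pd/C, EtOAc, rt
Reagents that add atoms: none
Why: Catalytic hydrogenolysis of a donor–acceptor aryl cyclopropane cleaves the C1–C6 bond, the one that is both benzylic and α to the carbonyl, so the aryl-bearing carbon becomes the benzylic CH2 while C5 is untouched and becomes C4 of 6 with R configuration (same spatial arrangement, new CIP ranking).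

Step 4
Reactants: 6 (R)-4-(3,4-dimethoxybenzyl)dihydrofuran-2(3H)-one
Product: 8 (3R,4S)-4-(3,4-dimethoxybenzyl)-3-hydroxydihydrofuran-2(3H)-one, via sodium enolate 7 (not isolated)
Conditions: NaN(SiMe3)2 (1.2 equiv), THF, −78 °C; then 3-phenyl-2-(phenylsulfonyl)oxaziridine (1.5 equiv), −78 °C; AcOH quench
Reagents that add atoms: 3-phenyl-2-(phenylsulfonyl)oxaziridine (Davis oxaziridine), O=S(=O)(c1ccccc1)N1OC1c1ccccc1
Why: Davis oxidation: the sodium enolate 7 takes electrophilic oxygen from the N-sulfonyloxaziridine on the face anti to the C4 benzyl group, giving the trans hydroxy lactone (3R at the new centre; this centre is planarised again in step 5, so its ratio is not critical).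

Step 5
Reactants: 8 (3R,4S)-4-(3,4-dimethoxybenzyl)-3-hydroxydihydrofuran-2(3H)-one; 9 3,4-bis(benzyloxy)benzyl chloride
Product: 11 (3S,4S)-3-[3,4-bis(benzyloxy)benzyl]-4-(3,4-dimethoxybenzyl)-3-hydroxydihydrofuran-2(3H)-one, via dilithium enediolate 10 (not isolated)
Conditions: LiN(iPr)2 (2.3 equiv), THF–DMPU, −78 to −40 °C; then 9 (1.2 equiv), Bu4NI (10 mol %), −78 to −20 °C; AcOH quench
Reagents that add atoms: none
Why: Alkylation of the α-oxido enolate (Fráter–Seebach-type dianion alkylation): the planar enediolate 10 is benzylated at carbon, its most nucleophilic site, on the face anti to the C4 dimethoxybenzyl group, which puts the two benzyl groups trans and the hydroxyl cis to the C4 substituent, i.e. 3S, with Bu4NI turning the chloride into the iodide in the flask.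

Step 6
Reactants: 11 (3S,4S)-3-[3,4-bis(benzyloxy)benzyl]-4-(3,4-dimethoxybenzyl)-3-hydroxydihydrofuran-2(3H)-one
Product: 12 (3S,4S)-3-(3,4-dihydroxybenzyl)-4-(3,4-dimethoxybenzyl)-3-hydroxydihydrofuran-2(3H)-one
Conditions: H2 (1 atm), 10% Pd/C, EtOAc–MeOH, rt; filtered and concentrated under argon
Reagents that add atoms: none
Why: Hydrogenolysis of the two aryl benzyl ethers over Pd/C frees the catechol; the methyl ethers, the lactone and the tertiary, non-benzylic alcohol are inert and no stereocentre is involved.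

## Compound list

1 | (E)-3-(3,4-dimethoxyphenyl)prop-2-en-1-ol | COc1ccc(/C=C/CO)cc1OC | starting material
2 | glyoxylic acid chloride p-toluenesulfonylhydrazone, (E)-2-(2-tosylhydrazinylidene)acetyl chloride | Cc1ccc(cc1)S(=O)(=O)N/N=C/C(Cl)=O | starting material
3 | (E)-3-(3,4-dimethoxyphenyl)allyl (E)-2-(2-tosylhydrazinylidene)acetate | COc1ccc(/C=C/COC(=O)/C=N/NS(=O)(=O)c2ccc(C)cc2)cc1OC | intermediate (not isolated)
4 | (E)-3-(3,4-dimethoxyphenyl)allyl 2-diazoacetate | COc1ccc(/C=C/COC(=O)C=[N+]=[N-])cc1OC | intermediate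
5 | (1S,5R,6R)-6-(3,4-dimethoxyphenyl)-3-oxabicyclo[3.1.0]hexan-2-one | O=C1OC[C@@H]2[C@@H](c3ccc(OC)c(OC)c3)[C@H]12 | intermediate
6 | (R)-4-(3,4-dimethoxybenzyl)dihydrofuran-2(3H)-one | O=C1C[C@@H](Cc2ccc(OC)c(OC)c2)CO1 | intermediate
7 | sodium (4R)-4-(3,4-dimethoxybenzyl)-4,5-dihydrofuran-2-olate | [Na+].[O-]C1=C[C@@H](Cc2ccc(OC)c(OC)c2)CO1 | intermediate (not isolated)
8 | (3R,4S)-4-(3,4-dimethoxybenzyl)-3-hydroxydihydrofuran-2(3H)-one | COc1ccc(C[C@H]2COC(=O)[C@@H]2O)cc1OC | intermediate
9 | 3,4-bis(benzyloxy)benzyl chloride, 4-(chloromethyl)-1,2-bis(benzyloxy)benzene | ClCc1ccc(OCc2ccccc2)c(OCc2ccccc2)c1 | starting material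
10 | dilithium (4S)-4-(3,4-dimethoxybenzyl)-4,5-dihydrofuran-2,3-bis(olate) | [Li+].[Li+].[O-]C1=C([O-])[C@@H](Cc2ccc(OC)c(OC)c2)CO1 | intermediate (not isolated)
11 | (3S,4S)-3-[3,4-bis(benzyloxy)benzyl]-4-(3,4-dimethoxybenzyl)-3-hydroxydihydrofuran-2(3H)-one | COc1ccc(C[C@H]2COC(=O)[C@]2(O)Cc2ccc(OCc3ccccc3)c(OCc3ccccc3)c2)cc1OC | intermediate
12 | (3S,4S)-3-(3,4-dihydroxybenzyl)-4-(3,4-dimethoxybenzyl)-3-hydroxydihydrofuran-2(3H)-one | COc1ccc(C[C@H]2COC(=O)[C@]2(O)Cc2ccc(O)c(O)c2)cc1OC | target

## Step count and risks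

Total steps: 6. Longest linear sequence: 6 (1 → 4 → 5 → 6 → 8 → 11 → 12; 2 and 9 enter as bought reagents).

**Step 2.** The risks are the enantiomeric excess with an E-aryl alkene, carbene dimerisation, and the sense of induction. The choice of the 4R catalyst rests on my recollection of the sense reported for this ligand family; it is confirmed on 6 by optical rotation and corrected with the 4S catalyst if needed. The fallback sets out from 1 and comes back at 6. The alkene of 1 is hydrogenated (H2, Pd/C, EtOAc) to 3-(3,4-dimethoxyphenyl)propan-1-ol F1. F1 is acylated with 2 exactly as in step 1, passing in the flask through 3-(3,4-dimethoxyphenyl)propyl (E)-2-(2-tosylhydrazinylidene)acetate F2, to 3-(3,4-dimethoxyphenyl)propyl 2-diazoacetate F3. F3 is cyclised by enantioselective intramolecular carbene insertion into the C–H bond β to oxygen with Rh2(4R-MPPIM)4 (CH2Cl2, reflux, slow addition). This is the catalyst enantiomer expected to give (R)-6, again to be confirmed by rotation, and it delivers 6 directly, so the route resumes with step 4.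

**Step 3.** The risks are cleavage of the wrong cyclopropane bond (C5–C6, giving the α-benzyl lactone) or a sluggish reaction. The fallback sets out from 5 and comes back at 6. The push–pull cyclopropane is opened ionically with PhSH (2 equiv) and Sc(OTf)3 (10 mol %) in CH2Cl2 at rt. The thiol adds at the cation-stabilised benzylic carbon and the C1–C6 bond breaks, giving (4R)-4-[(3,4-dimethoxyphenyl)(phenylsulfanyl)methyl]dihydrofuran-2(3H)-one F4 as either or both benzylic epimers. Raney Ni in EtOH at rt then removes the sulfur and gives 6.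

**Step 5.** The risks are O- instead of C-alkylation of the dianion, incomplete dianion formation, and a low diastereomer ratio. The fallback sets out from 8 and comes back at 11. The hydroxyl is silylated (TBSCl, imidazole, DMF) to (3R,4S)-3-[(tert-butyldimethylsilyl)oxy]-4-(3,4-dimethoxybenzyl)dihydrofuran-2(3H)-one F5. LiN(iPr)2 (1.15 equiv, THF, −78 °C) gives lithium (4S)-3-[(tert-butyldimethylsilyl)oxy]-4-(3,4-dimethoxybenzyl)-4,5-dihydrofuran-2-olate F6. F6 is alkylated with 9 and Bu4NI at −78 °C, again anti to the C4 group, to (3S,4S)-3-[3,4-bis(benzyloxy)benzyl]-3-[(tert-butyldimethylsilyl)oxy]-4-(3,4-dimethoxybenzyl)dihydrofuran-2(3H)-one F7. Bu4NF/AcOH in THF at 0 °C removes the silyl group and gives 11, which goes on to step 6.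

## Further compounds

F1 | step 2 | 3-(3,4-dimethoxyphenyl)propan-1-ol | COc1ccc(CCCO)cc1OC
F2 | step 2 | 3-(3,4-dimethoxyphenyl)propyl (E)-2-(2-tosylhydrazinylidene)acetate | COc1ccc(CCCOC(=O)/C=N/NS(=O)(=O)c2ccc(C)cc2)cc1OC
F3 | step 2 | 3-(3,4-dimethoxyphenyl)propyl 2-diazoacetate | COc1ccc(CCCOC(=O)C=[N+]=[N-])cc1OC
F4 | step 3 | (4R)-4-[(3,4-dimethoxyphenyl)(phenylsulfanyl)methyl]dihydrofuran-2(3H)-one (benzylic carbon not defined) | O=C1C[C@@H](C(Sc2ccccc2)c2ccc(OC)c(OC)c2)CO1
F5 | step 5 | (3R,4S)-3-[(tert-butyldimethylsilyl)oxy]-4-(3,4-dimethoxybenzyl)dihydrofuran-2(3H)-one | COc1ccc(C[C@H]2COC(=O)[C@@H]2O[Si](C)(C)C(C)(C)C)cc1OC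
F6 | step 5 | lithium (4S)-3-[(tert-butyldimethylsilyl)oxy]-4-(3,4-dimethoxybenzyl)-4,5-dihydrofuran-2-olate | [Li+].[O-]C1=C(O[Si](C)(C)C(C)(C)C)[C@@H](Cc2ccc(OC)c(OC)c2)CO1
F7 | step 5 | (3S,4S)-3-[3,4-bis(benzyloxy)benzyl]-3-[(tert-butyldimethylsilyl)oxy]-4-(3,4-dimethoxybenzyl)dihydrofuran-2(3H)-one | COc1ccc(C[C@H]2COC(=O)[C@]2(O[Si](C)(C)C(C)(C)C)Cc2ccc(OCc3ccccc3)c(OCc3ccccc3)c2)cc1OC
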